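**Retrosynthetic overview**
- The target is the 16,19-di-O-acetate of the (13E)-16,19-dihydroxy acid.
- Key step: the C16–O bond and the 13E geometry come from a [2,3]-sigmatropic shift of a C14 allylic selenoxide on a 13(16)-ene-15-oic acid.
- That selenoxide comes from the dienediolate released by selenium–lithium exchange of a γ-seleno acid, itself made by SN2 opening of the 15,16-olide; C3–OH is removed through a cyclic 3,19-thionocarbonate.
- The 15,16-olide comes by lactone transposition (reduction to the Z-diol, MnO2 relactonisation) of the 16,15-olide obtained from andrographolide by SN2′ hydride displacement of its 14-acetate.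
- Rings: rings A and B with C4, C5, C9 and C10 are bought intact in andrographolide; no carbocycle is formed, only the butenolide is re-formed (step 4) and opened (step 7).

Convention: labdane numbering (C1–C20); the target is read as (4R,5S,9R,10S,13E)-16,19-diacetoxy-ent-labda-8(17),13-dien-15-oic acid, with the ring configuration of andrographolide. The route is designed from known reaction classes and has not been run.

**Step 1**
Reactants: 1 andrographolide
Product: 2 3,14,19-tri-O-acetylandrographolide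
Conditions: Ac2O, pyridine, rt
Reagents that add atoms: acetic anhydride CC(=O)OC(C)=O
Why: Exhaustive O-acetylation (nucleophilic acyl substitution) turns the allylic 14-OH into a leaving group and masks 3-OH and 19-OH without touching any stereocentre.

**Step 2**
Reactants: 2 3,14,19-tri-O-acetylandrographolide
Product: 3 3,19-di-O-acetyl-14-deoxyandrographolide
Conditions: NaBH4, THF/i-PrOH, −10 → 0 °C; aq. NH4Cl
Reagents that add atoms: none
Why: SN2′ hydride displacement of the Baylis–Hillman-type allylic acetate (hydride at C12, loss of the C14 acetate) moves the alkene into the ring as the α-substituted butenolide; the C14 stereocentre disappears and none is created.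

**Step 3**
Reactants: 3 3,19-di-O-acetyl-14-deoxyandrographolide
Product: 4 (13Z)-ent-labda-8(17),13-diene-3,15,16,19-tetrol
Conditions: i-Bu2AlH (excess), CH2Cl2/THF, −78 → 0 °C; aq. KNaC4H4O6 work-up
Reagents that add atoms: none
Why: 1,2-Hydride reduction of the lactone (ester to diol) and reductive cleavage of both acetates gives the ene-1,4-diol, whose Z geometry is inherited from the ring.

**Step 4**
Reactants: 4 (13Z)-ent-labda-8(17),13-diene-3,15,16,19-tetrol
Product: 6 3,19-dihydroxy-ent-labda-8(17),13-dien-15,16-olide, via lactol 5 (not isolated)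
Conditions: MnO2 (activated, excess), acetone, rt
Reagents that add atoms: none
Why: MnO2 oxidative lactonisation attacks only allylic carbinols and should prefer the less hindered C15–OH on the CH= terminus; the product closes to the lactol and is oxidised on, giving the transposed lactone while 3-OH and 19-OH stay untouched.

**Step 5**
Reactants: 6 3,19-dihydroxy-ent-labda-8(17),13-dien-15,16-olide
Product: 7 3,19-O-thiocarbonyl-3,19-dihydroxy-ent-labda-8(17),13-dien-15,16-olide
Conditions: 1,1'-thiocarbonyldiimidazole, DMAP (cat.), THF, reflux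
Reagents that add atoms: 1,1'-thiocarbonyldiimidazole S=C(n1ccnc1)n1ccnc1
Why: Thiocarbonylation of the cis-disposed equatorial 3-OH and axial C19–OH (the pair that also forms the acetonide) closes a six-membered cyclic thionocarbonate.

**Step 6**
Reactants: 7 3,19-O-thiocarbonyl-3,19-dihydroxy-ent-labda-8(17),13-dien-15,16-olide
Product: 9 19-hydroxy-ent-labda-8(17),13-dien-15,16-olide, via stannyl thiolcarbonate 8 (not isolated)
Conditions: Bu3SnH, AIBN (cat.), toluene, 110 °C; then MeOH/H2O, 50 °C
Reagents that add atoms: tributyltin hydride CCCC[SnH](CCCC)CCCC (tin held only in 8; 9 gains only H)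
Why: Barton–McCombie-type radical deoxygenation of a cyclic thionocarbonate: the stannyl radical adduct fragments to the secondary C3 radical rather than the primary neopentyl C19 radical, hydrogen transfer gives C3H2, and hydrolysis of the stannyl thiolcarbonate frees the 19-OH.

**Step 7**
Reactants: 9 19-hydroxy-ent-labda-8(17),13-dien-15,16-olide
Product: 10 (13Z)-19-hydroxy-16-(phenylselanyl)-ent-labda-8(17),13-dien-15-oic acid
Conditions: PhSeNa (from PhSeSePh, Na), 18-crown-6, THF, reflux; then 1 M HCl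
Reagents that add atoms: sodium benzeneselenolate [Na+].[Se-]c1ccccc1 (made in the flask from diphenyl diselenide c1ccc(cc1)[Se][Se]c1ccccc1 and Na)
Why: SN2 alkyl–oxygen cleavage of the lactone by the soft selenolate at the allylic primary C16 opens the ring (reductive cleavage is stereoelectronically poor for the in-plane C16–O bond); the Z geometry is lost in the next step and does not matter.

**Step 8**
Reactants: 10 (13Z)-19-hydroxy-16-(phenylselanyl)-ent-labda-8(17),13-dien-15-oic acid
Product: 15 (13E)-16,19-dihydroxy-ent-labda-8(17),13-dien-15-oic acid, via trilithium dienediolate 11 (not isolated), via C14 allylic selenide 12 (not isolated), via selenoxide 13 (not isolated), via selenenate ester 14 (not isolated)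
Conditions: n-BuLi (3.2 equiv), THF, −78 °C; PhSeBr (1.1 equiv), −78 °C; AcOH; then NaIO4, MeOH/H2O, 0 °C → rt
Reagents that add atoms: sodium periodate [Na+].[O-]I(=O)(=O)=O (oxygen at C16 of 15); benzeneselenenyl bromide Br[Se]c1ccccc1 (selenium held in 12–14 only); n-butyllithium [Li]CCCC (lithium held in 11 only)
Why: Selenium–lithium exchange (the vinylogous form of enolate generation from α-seleno carbonyls) gives the dienediolate, which is selenenylated at C14, and oxidation triggers the selenoxide [2,3]-sigmatropic rearrangement that forms the C16–O bond through an envelope transition state with the C14 carboxyl pseudo-equatorial, so the carboxyl ends cis to C12 (13E), while any Z isomer relactonises to 9 and is recycled.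

**Step 9**
Reactants: 15 (13E)-16,19-dihydroxy-ent-labda-8(17),13-dien-15-oic acid
Product: 17 (13E)-16,19-diacetoxy-ent-labda-8(17),13-dien-15-oic acid, via mixed anhydride 16 (not isolated)
Conditions: Ac2O, pyridine, DMAP (cat.), CH2Cl2, rt; then H2O
Reagents that add atoms: acetic anhydride CC(=O)OC(C)=O
Why: DMAP-catalysed O-acetylation esterifies both primary alcohols, and the carboxylic–acetic mixed anhydride formed alongside is hydrolysed in the aqueous work-up; the E acid cannot lactonise.

**Compound list**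
1 | andrographolide, (3R,4R,5S,9R,10S,12E,14S)-3,14,19-trihydroxy-ent-labda-8(17),12-dien-16,15-olide | C[C@@]12CC[C@H]([C@@]([C@H]1CCC(=C)[C@H]2C/C=C/3\[C@@H](COC3=O)O)(C)CO)O | starting material
2 | 3,14,19-tri-O-acetylandrographolide (3R,4R,5S,9R,10S,12E,14S) | C[C@@]12CC[C@H]([C@@]([C@H]1CCC(=C)[C@H]2C/C=C/3\[C@@H](COC3=O)OC(C)=O)(C)COC(C)=O)OC(C)=O | intermediate
3 | 3,19-di-O-acetyl-14-deoxyandrographolide, (3R,4R,5S,9R,10S)-3,19-diacetoxy-ent-labda-8(17),13-dien-16,15-olide | C[C@@]12CC[C@H]([C@@]([C@H]1CCC(=C)[C@H]2CCC3=CCOC3=O)(C)COC(C)=O)OC(C)=O | intermediate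
4 | (3R,4R,5S,9R,10S,13Z)-ent-labda-8(17),13-diene-3,15,16,19-tetrol | C[C@@]12CC[C@H]([C@@]([C@H]1CCC(=C)[C@H]2CC/C(CO)=C/CO)(C)CO)O | intermediate
5 | lactol, (3R,4R,5S,9R,10S)-15,16-epoxy-ent-labda-8(17),13-diene-3,15,19-triol (C15 epimers) | C[C@@]12CC[C@H]([C@@]([C@H]1CCC(=C)[C@H]2CCC3=CC(O)OC3)(C)CO)O | intermediate (not isolated)
6 | (3R,4R,5S,9R,10S)-3,19-dihydroxy-ent-labda-8(17),13-dien-15,16-olide | C[C@@]12CC[C@H]([C@@]([C@H]1CCC(=C)[C@H]2CCC3=CC(=O)OC3)(C)CO)O | intermediate
7 | cyclic 3,19-thionocarbonate of 6 (3R,4R,5S,9R,10S) | C[C@@]12CC[C@H]([C@@]([C@H]1CCC(=C)[C@H]2CCC3=CC(=O)OC3)(C)COC4=S)O4 | intermediate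
8 | 19-O-[(tributylstannylsulfanyl)carbonyl] derivative of 9 (4R,5S,9R,10S) | C[C@@]12CCC[C@@]([C@H]1CCC(=C)[C@H]2CCC3=CC(=O)OC3)(C)COC(=O)S[Sn](CCCC)(CCCC)CCCC | intermediate (not isolated)
9 | (4R,5S,9R,10S)-19-hydroxy-ent-labda-8(17),13-dien-15,16-olide | C[C@@]12CCC[C@@]([C@H]1CCC(=C)[C@H]2CCC3=CC(=O)OC3)(C)CO | intermediate
10 | (4R,5S,9R,10S,13Z)-19-hydroxy-16-(phenylselanyl)-ent-labda-8(17),13-dien-15-oic acid | C[C@@]12CCC[C@@]([C@H]1CCC(=C)[C@H]2CC/C(C[Se]c3ccccc3)=C/C(=O)O)(C)CO | intermediate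
11 | trilithium (4R,5S,9R,10S)-19-oxido-ent-labda-8(17),13(16),14-triene-15,15-diolate | C[C@@]12CCC[C@@]([C@H]1CCC(=C)[C@H]2CCC(=C)C=C([O-])[O-])(C)C[O-].[Li+].[Li+].[Li+] | intermediate (not isolated)
12 | (4R,5S,9R,10S)-19-hydroxy-14-(phenylselanyl)-ent-labda-8(17),13(16)-dien-15-oic acid (C14 epimers) | C[C@@]12CCC[C@@]([C@H]1CCC(=C)[C@H]2CCC(=C)C([Se]c3ccccc3)C(=O)O)(C)CO | intermediate (not isolated)
13 | (4R,5S,9R,10S)-19-hydroxy-14-(phenylseleninyl)-ent-labda-8(17),13(16)-dien-15-oic acid | C[C@@]12CCC[C@@]([C@H]1CCC(=C)[C@H]2CCC(=C)C([Se](=O)c3ccccc3)C(=O)O)(C)CO | intermediate (not isolated)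
14 | (4R,5S,9R,10S,13E)-19-hydroxy-16-(phenylselanyloxy)-ent-labda-8(17),13-dien-15-oic acid | C[C@@]12CCC[C@@]([C@H]1CCC(=C)[C@H]2CC/C(=C\C(=O)O)CO[Se]c3ccccc3)(C)CO | intermediate (not isolated)
15 | (4R,5S,9R,10S,13E)-16,19-dihydroxy-ent-labda-8(17),13-dien-15-oic acid | C[C@@]12CCC[C@@]([C@H]1CCC(=C)[C@H]2CC/C(=C\C(=O)O)CO)(C)CO | intermediate
16 | acetic (4R,5S,9R,10S,13E)-16,19-diacetoxy-ent-labda-8(17),13-dien-15-oic anhydride | C[C@@]12CCC[C@@]([C@H]1CCC(=C)[C@H]2CC/C(=C\C(=O)OC(C)=O)COC(C)=O)(C)COC(C)=O | intermediate (not isolated)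
17 | (4R,5S,9R,10S,13E)-16,19-diacetoxy-ent-labda-8(17),13-dien-15-oic acid | C[C@@]12CCC[C@@]([C@H]1CCC(=C)[C@H]2CC/C(=C\C(=O)O)COC(C)=O)(C)COC(C)=O | target

**Totals**
Total step count: 9. Longest linear sequence: 9 (fully linear from 1).

**Steps most likely to fail, with fallbacks**

Step 8 (one-pot exchange, selenenylation, [2,3] shift). Risks are butyl addition to the carboxylate, γ-attack of PhSeBr and 1,3-selenium shift in 12. The fallback sets out from 10 and uses sulfur. Bu3SnH/AIBN (toluene, 80 °C) removes the allylic selenium by a radical chain to give 19-hydroxy-ent-labda-8(17),13(16)-dien-15-oic acid F1; any conjugated 13E isomer formed alongside feeds the same dienediolate. LiN(i-Pr)2 (3.3 equiv, THF, −78 °C) then PhSSPh sulfenylates C14 to the 14-(phenylsulfanyl) acid F2, which does not undergo 1,3-shift and can be purified. NaIO4 gives the 14-(phenylsulfinyl) acid F3. Warming with Et2NH in MeOH drains the sulfoxide–sulfenate equilibrium ([2,3], Mislow–Evans) through the 16-(phenylsulfanyloxy) acid F4 to 15, where the route is rejoined.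

Step 4 (regiochemistry of the MnO2 lactonisation). If oxidation at C16 competes, the transposition is done through the furan, setting out from 3. i-Bu2AlH (excess, CH2Cl2, −78 °C, cold dilute H2SO4 quench) stops at the lactol, which aromatises, and frees both alcohols to give ent-15,16-epoxylabda-8(17),13(16),14-triene-3,19-diol F5. Rose-bengal-sensitised photooxygenation (O2, hν, i-Pr2NEt, CH2Cl2, −78 °C) adds singlet oxygen across the furan in a [4+2] cycloaddition to the 15,16-endoperoxide F6. The hindered base deprotonates F6 at the less hindered C15 bridgehead (Kornblum–DeLaMare) to give 3,16,19-trihydroxy-ent-labda-8(17),13-dien-15,16-olide F7. NaBH4 (EtOH, 0 °C, then acidification) reduces the lactol carbon and the route is rejoined at 6.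

Step 2 (SN2′ hydride reduction). Base-induced elimination to the 11,13-diene or over-reduction may compete. The fallback sets out from 1 and needs no acetates. Mitsunobu alkylation of 2-nitrobenzenesulfonylhydrazide (PPh3, DEAD, THF, −30 °C) at the allylic 14-OH, with inversion, gives the 14-(N-sulfonylhydrazino) compound F8; the neopentyl 19-OH and hindered 3-OH are not displaced. On warming to rt F8 loses the sulfinic acid to the allylic diazene F9. Retro-ene ([1,5]-sigmatropic) loss of N2 from F9 delivers hydrogen to C12 and gives 14-deoxyandrographolide F10. i-Bu2AlH reduction as in step 3 rejoins the route at 4.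

**Further compounds**
F1 | step 8 | (4R,5S,9R,10S)-19-hydroxy-ent-labda-8(17),13(16)-dien-15-oic acid | C[C@@]12CCC[C@@]([C@H]1CCC(=C)[C@H]2CCC(=C)CC(=O)O)(C)CO
F2 | step 8 | (4R,5S,9R,10S)-19-hydroxy-14-(phenylsulfanyl)-ent-labda-8(17),13(16)-dien-15-oic acid | C[C@@]12CCC[C@@]([C@H]1CCC(=C)[C@H]2CCC(=C)C(Sc3ccccc3)C(=O)O)(C)CO
F3 | step 8 | (4R,5S,9R,10S)-19-hydroxy-14-(phenylsulfinyl)-ent-labda-8(17),13(16)-dien-15-oic acid | C[C@@]12CCC[C@@]([C@H]1CCC(=C)[C@H]2CCC(=C)C(S(=O)c3ccccc3)C(=O)O)(C)CO
F4 | step 8 | (4R,5S,9R,10S,13E)-19-hydroxy-16-(phenylsulfanyloxy)-ent-labda-8(17),13-dien-15-oic acid | C[C@@]12CCC[C@@]([C@H]1CCC(=C)[C@H]2CC/C(=C\C(=O)O)COSc3ccccc3)(C)CO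
F5 | step 4 | (3R,4R,5S,9R,10S)-ent-15,16-epoxylabda-8(17),13(16),14-triene-3,19-diol | C[C@@]12CC[C@H]([C@@]([C@H]1CCC(=C)[C@H]2CCc3ccoc3)(C)CO)O
F6 | step 4 | 15,16-endoperoxide of F5 (2,3,7-trioxabicyclo[2.2.1]hept-5-ene) | C[C@@]12CC[C@H]([C@@]([C@H]1CCC(=C)[C@H]2CCC3=CC4OOC3O4)(C)CO)O
F7 | step 4 | (3R,4R,5S,9R,10S)-3,16,19-trihydroxy-ent-labda-8(17),13-dien-15,16-olide (C16 epimers) | C[C@@]12CC[C@H]([C@@]([C@H]1CCC(=C)[C@H]2CCC3=CC(=O)OC3O)(C)CO)O
F8 | step 2 | 14-deoxy-14-[1-(2-nitrophenylsulfonyl)hydrazin-1-yl]andrographolide (14R, inverted) | C[C@@]12CC[C@H]([C@@]([C@H]1CCC(=C)[C@H]2C/C=C/3\[C@H](COC3=O)N(N)S(=O)(=O)c4ccccc4[N+](=O)[O-])(C)CO)O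
F9 | step 2 | 14-deoxy-14-diazenylandrographolide (allylic diazene) | C[C@@]12CC[C@H]([C@@]([C@H]1CCC(=C)[C@H]2C/C=C/3\[C@H](COC3=O)N=N)(C)CO)O
F10 | step 2 | 14-deoxyandrographolide, (3R,4R,5S,9R,10S)-3,19-dihydroxy-ent-labda-8(17),13-dien-16,15-olide | C[C@@]12CC[C@H]([C@@]([C@H]1CCC(=C)[C@H]2CCC3=CCOC3=O)(C)CO)O
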